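**Strategy.** Ring A (C4–C8) is disconnected at C6–C7. The feature exploited is the tertiary carbinol C7, which lies 1,5 to C6 beside the oxygenated C5 and points its methyl group into the cleft between rings A and C. It is made from a secondary silyl ether C7–H: a dirhodium carbenoid at C6 inserts into that bond with retention, closing ring A as the C5 ketone and creating the quaternary centre in one operation. The precursor is the cis-fused ring B/ring C bicycle whose C4 diazoacetyl and C8 (S)-1-silyloxyethyl arms are both endo. It comes from a silicon-tethered enone–alkyne photocycloaddition and a hydroxyl-directed hydrogenation.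

Key step: step 15

**Remarks on the chemistry.**
- Atom labels follow the target: C1 (tigloyloxy CH), C2, C3 (methyl-bearing quaternary), C4, C5 (acetoxy CH), C6, C7 (methyl carbinol), C8, C9 (lactone oxygen), O10, C11, C12, C13. Ring A = C4–C8, ring B = C3/C4/C8/C9, ring C = C1/C2/C3/C9/C13, ring D = butenolide.
- Read from the target SMILES, rings A and C lie on the same face of ring B (cis-syn-cis). C3–CH3, C9–O, H4 and H8 stand on the other face. C1–O, C5–O and C7–O point out of the cleft (exo); C7–CH3 points into it (endo). Compounds 19 and 20 were checked against this: insertion with retention requires the (7S) silyl ether, and both arms must be cis to ring C.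
- Assumption for step 4: the tether methyl sits equatorial in a chair-like six-membered closure. On that model the (R)-configured tether gives the required configuration at C3 and C9, and C7 is then reset in steps 7 and 8.

**Route**

Step 1
Reactants: 1 (R)-but-3-yn-2-ol
Product: 2 (R)-pent-2-yne-1,4-diol
Conditions: n-BuLi (2.2 equiv), THF, −78 to 0 °C; (CH2O)n, 0 °C to rt; aq. NH4Cl
Reagents that add atoms: formaldehyde (as paraformaldehyde), C=O
Why: Acetylide hydroxymethylation; the alkoxide–acetylide dianion reacts with formaldehyde at carbon only and the carbinol centre is not involved.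

Step 2
Reactants: 2 (R)-pent-2-yne-1,4-diol
Product: 3 (R)-4-hydroxypent-2-yn-1-yl pivalate
Conditions: PivCl (1.0 equiv), pyridine, CH2Cl2, −20 °C
Reagents that add atoms: pivaloyl chloride, CC(C)(C)C(Cl)=O
Why: Selective acylation; the bulky acid chloride esterifies the primary propargylic hydroxyl faster than the secondary one at low temperature.

Step 3
Reactants: 3 (R)-4-hydroxypent-2-yn-1-yl pivalate, 4 2-hydroxy-3-methylcyclopent-2-en-1-one
Product: 6 silaketal-tethered enone, via chlorosilyl ether 5 (not isolated)
Conditions: i-Pr2SiCl2 (1.1 equiv), Et3N, DMAP (cat.), CH2Cl2, 0 °C; then 4, imidazole, rt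
Reagents that add atoms: dichlorodiisopropylsilane, CC(C)[Si](Cl)(Cl)C(C)C
Why: Stepwise substitution at silicon (unsymmetrical silaketal formation); the isopropyl groups slow the second displacement, so monochloride 5 forms first and then silylates the acidic enol oxygen of 4.

Step 4
Reactants: 6 silaketal-tethered enone
Product: 7 tethered cyclobutene cycloadduct (7R)
Conditions: hν (350 nm, Pyrex), degassed CH2Cl2 (0.01 M), 0 °C
Reagents that add atoms: none
Why: Intramolecular enone–alkyne [2+2] photocycloaddition through the triplet enone; the four-atom O–Si–O–C tether on the α-carbon allows only the straight mode (C9–C8 and C3–C4 bonds), cis fusion of rings B and C is compulsory, and the equatorial tether methyl is expected to select the enone face that sets C3 and C9 as drawn.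

Step 5
Reactants: 7 tethered cyclobutene cycloadduct (7R)
Product: 8 dioxolane of 7
Conditions: TMSOCH2CH2OTMS, TMSOTf (5 mol %), CH2Cl2, −78 to −20 °C
Reagents that add atoms: 1,2-bis(trimethylsilyloxy)ethane, C[Si](C)(C)OCCO[Si](C)(C)C
Why: Ketalisation with the bis-silyl glycol under silyl triflate catalysis suits a hindered ketone and runs cold and anhydrous, so the silaketal and the cyclobutene survive and the C13 ketone is masked before C9–OH is ever set free next to it.

Step 6
Reactants: 8 dioxolane of 7
Product: 9 (7R)-diol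
Conditions: HF·pyridine, pyridine, THF, 0 °C to rt
Reagents that add atoms: none
Why: Fluoride-driven cleavage of the dialkoxysilane (strong Si–F bonds) in buffered medium leaves the dioxolane and the pivalate untouched.

Step 7
Reactants: 9 (7R)-diol
Product: 10 cyclobutenyl methyl ketone
Conditions: MnO2 (activated, excess), CH2Cl2, rt
Reagents that add atoms: none
Why: Chemoselective allylic oxidation; MnO2 oxidises only the secondary allylic alcohol, the tertiary C9–OH is inert, and the auxiliary configuration at C7 is erased.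

Step 8
Reactants: 10 cyclobutenyl methyl ketone
Product: 11 (7S)-diol
Conditions: (R)-2-methyl-CBS-oxazaborolidine (0.2 equiv), catecholborane (2.2 equiv), toluene, −78 °C; aq. NaOH work-up
Reagents that add atoms: none
Why: CBS reduction under reagent control; the (R) catalyst distinguishes the fully substituted cyclobutenyl group from methyl and should give the (7S) allylic alcohol, while catecholborane turns the tertiary hydroxyl into a borate that carries no hydride.

Step 9
Reactants: 11 (7S)-diol
Product: 12 C7 TBS ether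
Conditions: TBSCl, imidazole, DMF, rt
Reagents that add atoms: tert-butyldimethylsilyl chloride, CC(C)(C)[Si](C)(C)Cl
Why: Imidazole-promoted silylation of the secondary alcohol; the hindered tertiary C9–OH does not react and stays free as the directing group.

Step 10
Reactants: 12 C7 TBS ether
Product: 13 cis-endo cyclobutane
Conditions: H2 (4 atm), [Ir(cod)(PCy3)(py)]PF6 (10 mol %), CH2Cl2, rt
Reagents that add atoms: none
Why: Hydroxyl-directed homogeneous hydrogenation; the cationic iridium catalyst binds the tertiary C9–OH on the exo face and adds both hydrogens to the strained tetrasubstituted cyclobutene from that face, which places H4 and H8 exo and both arms endo (new stereocentres C4 and C8).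

Step 11
Reactants: 13 cis-endo cyclobutane
Product: 14 C9 TES ether
Conditions: TESOTf, 2,6-lutidine, CH2Cl2, −78 to 0 °C
Reagents that add atoms: triethylsilyl trifluoromethanesulfonate, CC[Si](CC)(CC)OS(=O)(=O)C(F)(F)F
Why: Silyl triflate with a hindered pyridine base silylates even tertiary alcohols at low temperature without touching the ketal.

Step 12
Reactants: 14 C9 TES ether
Product: 15 primary alcohol
Conditions: i-Bu2AlH (2.5 equiv), CH2Cl2, −78 °C; Rochelle salt
Reagents that add atoms: none
Why: Reductive cleavage of the pivalate ester by hydride at low temperature spares the silyl ethers and the ketal.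

Step 13
Reactants: 15 primary alcohol
Product: 17 carboxylic acid, via aldehyde 16 (not isolated)
Conditions: TEMPO (0.2 equiv), PhI(OAc)2 (2.5 equiv), MeCN/pH 7 buffer, rt
Reagents that add atoms: water, O
Why: Oxoammonium (TEMPO) oxidation takes the primary alcohol through the aldehyde and its hydrate to the acid in buffered medium, which protects the ketal, the silyl ethers and the epimerisable endo centre C4.

Step 14
Reactants: 17 carboxylic acid
Product: 19 diazomethyl ketone, via acid chloride 18 (not isolated)
Conditions: 1-chloro-N,N,2-trimethylprop-1-en-1-amine, CH2Cl2, 0 °C to rt; then TMSCHN2 (2.5 equiv), MeCN/THF, 0 °C to rt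
Reagents that add atoms: (trimethylsilyl)diazomethane, C[Si](C)(C)C=[N+]=[N-]
Why: Acylation of a diazoalkane (Arndt–Eistert type); the acid chloride is formed under neutral conditions and acylates the reagent at carbon, and loss of the silyl group as chlorosilane gives the diazomethyl ketone without base and hence without epimerisation at C4.

Step 15
Reactants: 19 diazomethyl ketone
Product: 20 tricyclic ring A ketone
Conditions: Rh2(OAc)4 (2 mol %), CH2Cl2 (0.005 M, slow addition of 19), rt
Reagents that add atoms: none
Why: Dirhodium tetraacetate extrudes dinitrogen from the diazomethyl ketone and the electrophilic rhodium carbenoid at C6 inserts into the C7–H bond through a concerted three-centre, hydride-transfer-like transition state; the closest known reaction type is the rhodium-catalysed intramolecular 1,5 C–H insertion of α-diazo ketones into C–H bonds next to an ether oxygen to give cyclopentanones. Ring A closes in the 1,5-insertion mode, C6 bonding to C7 across the chain C6–C5–C4–C8–C7, so the new five-membered ring is cis-fused to ring B by necessity. The only new stereocentre, C7, is controlled by the (7S) silyl ether set in step 8, because insertion replaces hydrogen by carbon with retention and so places the methyl group endo and the oxygen exo. The step needs site selectivity for C7–H over the C2 methylene and C3 methyl C–H bonds, which are also 1,5-related, and over ylide formation at oxygen. The silyloxy lone pair makes the tertiary C7–H the most hydridic bond within reach, the cis-endo placement of both arms on ring B holds it against the carbenoid, the bulky TBS group shields its own oxygen, the C9 silyl ether lies on the opposite face, and the ketal oxygens could only close a seven-membered ylide.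

Step 16
Reactants: 20 tricyclic ring A ketone
Product: 21 5-endo alcohol
Conditions: NaBH4, MeOH/THF, −20 to 0 °C
Reagents that add atoms: none
Why: Borohydride reduction of the cyclopentanone; hydride can only arrive from the exo face of ring A because the endo face lies in the cleft against ring C, so the new stereocentre C5 carries an endo hydroxyl.

Step 17
Reactants: 21 5-endo alcohol
Product: 22 5-exo acetate
Conditions: PPh3, DIAD, AcOH, toluene, 0 to 40 °C
Reagents that add atoms: acetic acid, CC(=O)O
Why: Mitsunobu reaction; SN2 displacement of the oxyphosphonium by acetate from the open exo face inverts C5 and installs the exo acetate in one operation, with tertiary silyl ethers and the ketal inert.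

Step 18
Reactants: 22 5-exo acetate
Product: 23 α-ketol
Conditions: 1 M aq. HCl, THF, rt
Reagents that add atoms: water, O
Why: Acid hydrolysis removes the dioxolane and the tertiary triethylsilyl ether, both far more labile than the hindered tertiary TBS ether at C7 and the acetate; mild acid at room temperature is chosen to avoid ring-expanding α-ketol rearrangement of the cyclobutanol.

Step 19
Reactants: 23 α-ketol
Product: 26 ketodiol, via bis-silyl enol ether 24 (not isolated), via silyloxy ketone 25 (not isolated)
Conditions: TMSOTf, Et3N, CH2Cl2, 0 °C; m-CPBA, NaHCO3, CH2Cl2, −20 to 0 °C; 0.5 M HCl, THF/MeOH, 0 °C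
Reagents that add atoms: 3-chloroperoxybenzoic acid, OOC(=O)c1cccc(Cl)c1
Why: Rubottom oxidation; enolisation can only occur toward C1 (C9 is quaternary), the silyl enol ether is epoxidised from the exo face of ring C because the endo face is closed by ring A, and silyl migration then hydrolysis give the exo C1 alcohol (new stereocentre C1).

Step 20
Reactants: 26 ketodiol
Product: 27 C1 tiglate
Conditions: tigloyl chloride (1.5 equiv), pyridine, DMAP (cat.), CH2Cl2, 0 °C
Reagents that add atoms: tigloyl chloride, C/C=C(\C)C(Cl)=O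
Why: DMAP-catalysed acylation is selective for the secondary C1–OH over the hindered tertiary C9–OH, and the weak base avoids vinylketene formation so the (E)-alkene is kept.

Step 21
Reactants: 28 benzyl 2-(diethoxyphosphoryl)acetate
Product: 29 benzyl 2-(diethoxyphosphoryl)-3-(triisopropylsilyloxy)propanoate
Conditions: NaH (1.0 equiv), THF, 0 °C; i-Pr3SiOCH2Cl, 0 °C to rt
Reagents that add atoms: (triisopropylsiloxy)methyl chloride, ClCO[Si](C(C)C)(C(C)C)C(C)C
Why: Enolate C-alkylation; the phosphonate-stabilised ester enolate is alkylated by the reactive chloromethyl ether, which installs the protected hydroxymethyl group in one step.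

Step 22
Reactants: 29 benzyl 2-(diethoxyphosphoryl)-3-(triisopropylsilyloxy)propanoate
Product: 30 2-(diethoxyphosphoryl)-3-(triisopropylsilyloxy)propanoic acid
Conditions: H2 (1 atm), Pd/C, EtOAc, rt
Reagents that add atoms: none
Why: Hydrogenolysis of the benzyl ester frees the acid without touching the silyl ether or the phosphonate.

Step 23
Reactants: 27 C1 tiglate, 30 2-(diethoxyphosphoryl)-3-(triisopropylsilyloxy)propanoic acid
Product: 31 C9 phosphonate ester
Conditions: DCC, DMAP, CH2Cl2, 0 °C to rt
Reagents that add atoms: none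
Why: Steglich esterification; carbodiimide-activated phosphonoacetic acids acylate even tertiary alcohols (through the acylpyridinium or the derived ketene), C9–OH is the only free hydroxyl, and the phosphonate carbon is an inconsequential epimer mixture.

Step 24
Reactants: 31 C9 phosphonate ester
Product: 32 silyl-protected butenolide
Conditions: LiCl, DBU, MeCN, rt
Reagents that add atoms: none
Why: Intramolecular Horner–Wadsworth–Emmons olefination under LiCl/amine conditions closes ring D onto the C13 ketone and forms the tetrasubstituted C12=C13 bond, and the mild base spares the C1 and C5 esters.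

Step 25
Reactants: 32 silyl-protected butenolide
Product: 33 diol
Conditions: 48% aq. HF, MeCN, 0 °C to rt
Reagents that add atoms: none
Why: Acidic fluoride desilylation removes the primary triisopropylsilyl ether and the tertiary TBS ether in one operation, the esters and the lactone being stable to aqueous HF.

Step 26
Reactants: 33 diol
Product: 34 CNP0210373.1
Conditions: Ac2O, pyridine, CH2Cl2, 0 °C
Reagents that add atoms: acetic anhydride, CC(=O)OC(C)=O
Why: Selective acetylation of the primary allylic alcohol; the tertiary C7–OH is not acylated under these conditions, which completes the target.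

**Compound list**

1 | (R)-but-3-yn-2-ol | C[C@@H](O)C#C | starting material
2 | (R)-pent-2-yne-1,4-diol | C[C@@H](O)C#CCO | intermediate
3 | (R)-4-hydroxypent-2-yn-1-yl pivalate | C[C@@H](O)C#CCOC(=O)C(C)(C)C | intermediate
4 | 2-hydroxy-3-methylcyclopent-2-en-1-one | CC1=C(O)C(=O)CC1 | starting material
5 | chlorodiisopropylsilyl ether of 3 (not isolated) | C[C@@H](O[Si](Cl)(C(C)C)C(C)C)C#CCOC(=O)C(C)(C)C | intermediate
6 | silaketal-tethered enone: 3-methyl-2-silyloxycyclopent-2-enone joined through O–Si(i-Pr)2–O to the (R)-carbinol of 3 | CC1=C(O[Si](C(C)C)(C(C)C)O[C@H](C)C#CCOC(=O)C(C)(C)C)C(=O)CC1 | intermediate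
7 | cycloadduct: cis-fused rings B and C with C4=C8 cyclobutene, C13 ketone, C3–CH3 and C9–O exo, C4–CH2OPiv, (7R) carbinol bridged to O9 by Si(i-Pr)2 | C1C[C@]2(C)C(COC(=O)C(C)(C)C)=C3[C@@H](C)O[Si](C(C)C)(C(C)C)O[C@@]23C1=O | intermediate
8 | C13 ethylene ketal of 7 | C1C[C@]2(C)C(COC(=O)C(C)(C)C)=C3[C@@H](C)O[Si](C(C)C)(C(C)C)O[C@@]23C14OCCO4 | intermediate
9 | (7R)-diol: cyclobutene with C9–OH, C8–CH(OH)CH3, C4–CH2OPiv, C13 ketal | C1C[C@]2(C)C(COC(=O)C(C)(C)C)=C([C@@H](C)O)[C@]2(O)C13OCCO3 | intermediate
10 | cyclobutenyl methyl ketone (C7 ketone, C9–OH) | C1C[C@]2(C)C(COC(=O)C(C)(C)C)=C(C(C)=O)[C@]2(O)C13OCCO3 | intermediate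
11 | (7S)-diol | C1C[C@]2(C)C(COC(=O)C(C)(C)C)=C([C@H](C)O)[C@]2(O)C13OCCO3 | intermediate
12 | (7S) C7 TBS ether with C9–OH free | C1C[C@]2(C)C(COC(=O)C(C)(C)C)=C([C@H](C)O[Si](C)(C)C(C)(C)C)[C@]2(O)C13OCCO3 | intermediate
13 | cis-endo cyclobutane: C4–CH2OPiv and C8–(S)-CH(OTBS)CH3 both cis to ring C, C9–OH and C3–CH3 exo | C1C[C@]2(C)[C@H](COC(=O)C(C)(C)C)[C@H]([C@H](C)O[Si](C)(C)C(C)(C)C)[C@]2(O)C13OCCO3 | intermediate
14 | C9 TES ether of 13 | C1C[C@]2(C)[C@H](COC(=O)C(C)(C)C)[C@H]([C@H](C)O[Si](C)(C)C(C)(C)C)[C@]2(O[Si](CC)(CC)CC)C13OCCO3 | intermediate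
15 | C4 hydroxymethyl compound (primary alcohol) | C1C[C@]2(C)[C@H](CO)[C@H]([C@H](C)O[Si](C)(C)C(C)(C)C)[C@]2(O[Si](CC)(CC)CC)C13OCCO3 | intermediate
16 | C4 aldehyde (not isolated) | C1C[C@]2(C)[C@H](C=O)[C@H]([C@H](C)O[Si](C)(C)C(C)(C)C)[C@]2(O[Si](CC)(CC)CC)C13OCCO3 | intermediate
17 | C4 endo carboxylic acid | C1C[C@]2(C)[C@H](C(=O)O)[C@H]([C@H](C)O[Si](C)(C)C(C)(C)C)[C@]2(O[Si](CC)(CC)CC)C13OCCO3 | intermediate
18 | acid chloride (not isolated) | C1C[C@]2(C)[C@H](C(=O)Cl)[C@H]([C@H](C)O[Si](C)(C)C(C)(C)C)[C@]2(O[Si](CC)(CC)CC)C13OCCO3 | intermediate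
19 | cis-endo diazomethyl ketone with (7S) TBS ether, C9 TES ether, C13 ketal (key-step precursor) | C1C[C@]2(C)[C@H](C(=O)C=[N+]=[N-])[C@H]([C@H](C)O[Si](C)(C)C(C)(C)C)[C@]2(O[Si](CC)(CC)CC)C13OCCO3 | intermediate
20 | tricyclic ring A ketone: C5 ketone, quaternary C7 with CH3 endo and OTBS exo (key-step product) | C1C[C@]2(C)[C@@H]3C(=O)C[C@@](C)(O[Si](C)(C)C(C)(C)C)[C@@H]3[C@]2(O[Si](CC)(CC)CC)C13OCCO3 | intermediate
21 | C5 endo alcohol | C1C[C@]2(C)[C@@H]3[C@H](O)C[C@@](C)(O[Si](C)(C)C(C)(C)C)[C@@H]3[C@]2(O[Si](CC)(CC)CC)C13OCCO3 | intermediate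
22 | C5 exo acetate | C1C[C@]2(C)[C@@H]3[C@@H](OC(C)=O)C[C@@](C)(O[Si](C)(C)C(C)(C)C)[C@@H]3[C@]2(O[Si](CC)(CC)CC)C13OCCO3 | intermediate
23 | α-ketol: C13 ketone, C9–OH, C5–OAc, C7–OTBS | C1C[C@]2(C)[C@@H]3[C@@H](OC(C)=O)C[C@@](C)(O[Si](C)(C)C(C)(C)C)[C@@H]3[C@]2(O)C1=O | intermediate
24 | C13=C1 trimethylsilyl enol ether with C9–OTMS (not isolated) | C1C[C@]2(C)[C@@H]3[C@@H](OC(C)=O)C[C@@](C)(O[Si](C)(C)C(C)(C)C)[C@@H]3[C@]2(O[Si](C)(C)C)C(O[Si](C)(C)C)=1 | intermediate
25 | C1 exo OTMS, C9 OTMS ketone (not isolated) | C[Si](C)(C)O[C@H]1C[C@]2(C)[C@@H]3[C@@H](OC(C)=O)C[C@@](C)(O[Si](C)(C)C(C)(C)C)[C@@H]3[C@]2(O[Si](C)(C)C)C1=O | intermediate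
26 | ketodiol: C1 exo OH, C9–OH, C13 ketone | O[C@H]1C[C@]2(C)[C@@H]3[C@@H](OC(C)=O)C[C@@](C)(O[Si](C)(C)C(C)(C)C)[C@@H]3[C@]2(O)C1=O | intermediate
27 | C1 exo tiglate with C9–OH free | C/C=C(\C)C(=O)O[C@H]1C[C@]2(C)[C@@H]3[C@@H](OC(C)=O)C[C@@](C)(O[Si](C)(C)C(C)(C)C)[C@@H]3[C@]2(O)C1=O | intermediate
28 | benzyl 2-(diethoxyphosphoryl)acetate | CCOP(=O)(OCC)CC(=O)OCc1ccccc1 | starting material
29 | benzyl 2-(diethoxyphosphoryl)-3-(triisopropylsilyloxy)propanoate (racemic) | CCOP(=O)(OCC)C(CO[Si](C(C)C)(C(C)C)C(C)C)C(=O)OCc1ccccc1 | intermediate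
30 | 2-(diethoxyphosphoryl)-3-(triisopropylsilyloxy)propanoic acid (racemic) | CCOP(=O)(OCC)C(CO[Si](C(C)C)(C(C)C)C(C)C)C(=O)O | intermediate
31 | C9 ester of 30 (epimers at the phosphonate carbon) | C/C=C(\C)C(=O)O[C@H]1C[C@]2(C)[C@@H]3[C@@H](OC(C)=O)C[C@@](C)(O[Si](C)(C)C(C)(C)C)[C@@H]3[C@]2(OC(=O)C(CO[Si](C(C)C)(C(C)C)C(C)C)P(=O)(OCC)OCC)C1=O | intermediate
32 | butenolide with C12–CH2OTIPS and C7–OTBS | C/C=C(\C)C(=O)O[C@H]1C[C@]2(C)[C@@H]3[C@@H](OC(C)=O)C[C@@](C)(O[Si](C)(C)C(C)(C)C)[C@@H]3[C@@]23OC(=O)C(CO[Si](C(C)C)(C(C)C)C(C)C)=C13 | intermediate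
33 | diol: C7–OH and C12–CH2OH | C/C=C(\C)C(=O)O[C@H]1C[C@]2(C)[C@@H]3[C@@H](OC(C)=O)C[C@@](C)(O)[C@@H]3[C@@]23OC(=O)C(CO)=C13 | intermediate
34 | CNP0210373.1 | C/C=C(\C)C(=O)O[C@H]1C[C@]2(C)[C@@H]3[C@@H](OC(C)=O)C[C@@](C)(O)[C@@H]3[C@@]23OC(=O)C(COC(C)=O)=C13 | target

**Step count and risks**

Total: 26 steps. Longest linear sequence: 24 steps (steps 1–20 and 23–26, from 1 to 34); steps 21–22 prepare acid 30.

Steps most likely to fail:

1. Step 4 (photocycloaddition). The tether stereocentre may steer the alkyne to the other face of the enone (methyl axial instead of equatorial) or discriminate poorly, so that the major cycloadduct has the wrong configuration at C3 and C9. Prolonged irradiation may also trigger a 1,3-acyl shift of the β,γ-unsaturated ketone. The fallback changes the source of stereocontrol; it sets out from 4 and comes back to the route at 11. Commercial (S)-but-3-yn-2-ol is hydroxymethylated and monopivaloylated as in steps 1 and 2 to give (S)-pent-2-yne-1,4-diol F1 and (S)-4-hydroxypent-2-yn-1-yl pivalate F2. Tethering to 4 through the (S)-chlorosilyl ether F3 gives the (S)-tethered enone F4. Irradiation then leads to the (7S) cycloadduct F5, ketalisation as in step 5 to the (7S) ketal F6, and buffered HF·pyridine releases 11 directly, so that steps 7 and 8 fall away. If the two faces are attacked at similar rates in either series, the diastereomeric cycloadducts are separated by chromatography before going on.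

2. Step 15 (C–H insertion). The unstabilised acyl carbenoid may lose site selectivity (insertion into the C2 methylene, ylide formation at the silyl ether or ketal oxygen) or dimerise. The fallback uses a stabilised acceptor/acceptor carbenoid, the best-documented substrate class for retentive 1,5 insertion; it sets out from 17 and returns at 20. Carbonyldiimidazole converts 17 into the acyl imidazolide F7, and magnesium monobenzyl malonate extends it with loss of CO2 to the benzyl β-keto ester F8. Diazo transfer with 4-acetamidobenzenesulfonyl azide and Et3N gives the diazo β-keto ester F9, and Rh2(OAc)4 closes ring A to the cyclic β-keto ester F10. Hydrogenolysis over Pd/C gives the β-keto acid F11, which decarboxylates on gentle warming to 20.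

3. Step 17 (Mitsunobu inversion). The C5 hydroxyl lies in the cleft, so formation of the bulky oxyphosphonium may be slow and elimination toward C6 may take over. The fallback replaces phosphonium activation by a small sulfonate; it sets out from 21 and returns at 22. Tf2O and pyridine at −20 °C convert 21 into the C5 endo triflate F12, which is displaced with inversion by CsOAc and 18-crown-6 in toluene.

**Further compounds**

F1 | step 4 | (S)-pent-2-yne-1,4-diol | C[C@H](O)C#CCO
F2 | step 4 | (S)-4-hydroxypent-2-yn-1-yl pivalate | C[C@H](O)C#CCOC(=O)C(C)(C)C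
F3 | step 4 | (S)-chlorodiisopropylsilyl ether of F2 | C[C@H](O[Si](Cl)(C(C)C)C(C)C)C#CCOC(=O)C(C)(C)C
F4 | step 4 | (S)-silaketal-tethered enone | CC1=C(O[Si](C(C)C)(C(C)C)O[C@@H](C)C#CCOC(=O)C(C)(C)C)C(=O)CC1
F5 | step 4 | (7S) tethered cyclobutene cycloadduct | C1C[C@]2(C)C(COC(=O)C(C)(C)C)=C3[C@H](C)O[Si](C(C)C)(C(C)C)O[C@@]23C1=O
F6 | step 4 | C13 ethylene ketal of F5 | C1C[C@]2(C)C(COC(=O)C(C)(C)C)=C3[C@H](C)O[Si](C(C)C)(C(C)C)O[C@@]23C14OCCO4
F7 | step 15 | acyl imidazolide of 17 | C1C[C@]2(C)[C@H](C(=O)n4ccnc4)[C@H]([C@H](C)O[Si](C)(C)C(C)(C)C)[C@]2(O[Si](CC)(CC)CC)C13OCCO3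
F8 | step 15 | benzyl β-keto ester | C1C[C@]2(C)[C@H](C(=O)CC(=O)OCc4ccccc4)[C@H]([C@H](C)O[Si](C)(C)C(C)(C)C)[C@]2(O[Si](CC)(CC)CC)C13OCCO3
F9 | step 15 | benzyl α-diazo β-keto ester | C1C[C@]2(C)[C@H](C(=O)C(=[N+]=[N-])C(=O)OCc4ccccc4)[C@H]([C@H](C)O[Si](C)(C)C(C)(C)C)[C@]2(O[Si](CC)(CC)CC)C13OCCO3
F10 | step 15 | ring A β-keto ester (benzyl ester on C6) | C1C[C@]2(C)[C@@H]3C(=O)C(C(=O)OCc4ccccc4)[C@@](C)(O[Si](C)(C)C(C)(C)C)[C@@H]3[C@]2(O[Si](CC)(CC)CC)C13OCCO3
F11 | step 15 | ring A β-keto acid | C1C[C@]2(C)[C@@H]3C(=O)C(C(=O)O)[C@@](C)(O[Si](C)(C)C(C)(C)C)[C@@H]3[C@]2(O[Si](CC)(CC)CC)C13OCCO3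
F12 | step 17 | C5 endo triflate | C1C[C@]2(C)[C@@H]3[C@H](OS(=O)(=O)C(F)(F)F)C[C@@](C)(O[Si](C)(C)C(C)(C)C)[C@@H]3[C@]2(O[Si](CC)(CC)CC)C13OCCO3
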